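**Remark (assumption):** atoms are numbered as in fluorene: ring A = C1, C2, C3, C4, C4a, C9a (ene-dione); ring B = C4a, C4b, C8a, C9, C9a (five-membered); ring C = C4b, C5–C8, C8a (hydroquinone); ring D = C4a, C10, C11, C12, C9, C9a, with the bridge C10(H)=C11(CH3)–C12H2 and C10 on C4a; prenyl = C1'–C5' on C9a. On this numbering the SMILES is read as (4aR,9R,9aS); compounds 1, 3, 9 and 18 and all reagents are assumed to be commercial.

## Analysis of the target

The target is tetracyclic. Rings B and D together form a benzobicyclo[3.2.1]octadiene with bridgeheads C4a and C9, C9a as the one-carbon bridge, ring C as the two-carbon bridge and C10=C11–C12 as the three-carbon bridge; ring A is fused on the C4a–C9a bond. There are three contiguous stereocentres: C4a (quaternary, carrying an aryl, an alkenyl and an acyl carbon), C9a (quaternary, carrying prenyl) and C9 (tertiary, bridgehead). C4a and C9 are tied to each other by the bridge. C9a is independent: the prenyl group lies on the side of the C10–C12 bridge and C1 lies over ring C, so rings A and B are cis-fused. None of the three centres can epimerize, so each must be set correctly when it is made.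

The feature that the strategy uses is that rings A, B and C with the oxygens on C1, C4, C5 and C8 are a fluorene-1,4,5,8-tetraol in disguise. Ring A has lost its aromaticity because its two ring-fusion carbons are C-alkylated: C4a (ortho to the C4 oxygen) by C10, and C9a (ortho to the C1 oxygen) by C1'. Without these two bonds the C9-substituted fluorene has a mirror plane through C9, and rings A and C are enantiotopic.

Sensitive groups are the ene-dione (Michael acceptor, base), the free hydroquinone (air oxidation) and the prenyl group (acid, oxidants, metathesis). The difficulties are the vicinal quaternary carbons C4a/C9a, the position of the ring D alkene at C10=C11 (not the pattern a Diels–Alder reaction on a C4a=C9a dienophile would leave), the face of C9a, and absolute control in a skeleton that is almost symmetric.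

## Retrosynthetic reasoning

**22 ⇒ 20 (through 21).** Only the O–CH3 bond at C8 is cut. Ring C of 20 is a p-methoxyphenol, so the methyl group can be removed by oxidation to quinone 21 and reduction, without the Lewis acids that prenyl and ene-dione would not survive. The forward step must leave both alkenes alone and reduce only the quinone.

**20 ⇒ 17 + 18.** The C9a–C1' bond is cut. In 17, C4a is quaternary and C2/C3 are vinylic, so C9a is the only carbon that can form an enolate; regiochemistry is fixed. The forward alkylation has to take place on the face of C9a that is syn to the C10–C12 bridge and anti to ring C.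

**17 ⇒ 15 (through 16), the key disconnection.** The C4a–C10 bond is cut. This opens ring D, removes the bicyclo[3.2.1] core and both stereocentres C4a and C9, and returns ring A to a phenol: 15 is flat, achiral and Cs-symmetric. The cut is made here because C4a is the ortho carbon of the C4 phenol and C10 is an sp2 carbon, so the bond is an enolate/alkenyl halide union that also fixes the alkene at C10=C11. The forward reaction must choose one of two enantiotopic phenol rings, bond at carbon and not oxygen, and bond at C4a and not C9a.

**15 ⇒ 14 ⇒ 8 + 12.** The C9–C12 bond is cut; forward, the fluorenyl anion of 8 is alkylated. The bay oxygens (C4, C5) carry isopropyl groups and the C1/C8 oxygens methyl groups, so that only the bay phenols are freed before the key step. The C1 methyl ether blocks the competing phenoxide that would activate C9a.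

**12 ⇒ 11 ⇒ 9.** The Z-alkenyl iodide is traced to alkyne 9: the C11–CH3 and C10–I bonds are made across the triple bond in an anti sense, which gives the geometry the ring closure needs.

**8 ⇒ 7 ⇒ 6 ⇒ 2 (twice) + 3; 2 ⇒ 1.** Ring B is opened at the biaryl bond C4a–C4b, and C9 is traced to formate 3, which joins two molecules of 2 through aryllithium 4 and aldehyde 5. The bromine of 1 first directs the metalation and then supplies the biaryl bond; the symmetry means one aryl unit is made once and used twice.

## Alternatives that were turned down

**Alternative 1:** the textbook route. Ring D is cut at C10=C11 (ring-closing metathesis), and the quaternary centres are cut at C4a–C10 and C9a–C1' (conjugate addition of a vinyl nucleophile to a fluorene-1,4-quinone, then trapping of the enolate with a prenyl halide). The forward key step is metathesis of triene A1. It was turned down for four reasons. The ruthenium alkylidene on the C4a vinyl group has a cis-vicinal prenyl group, and closure onto it to an unstrained cyclopentene should outrun closure onto the 1,1-disubstituted methallyl alkene to the strained bridged ring. The vinyl and methallyl groups must be cis across ring B, against the bias of a nucleophile to add anti to the C9 substituent. The quinone has two β-carbons (C4a and C9a), so the conjugate addition is not regio-defined. The three stereocentres are set one at a time with no source of absolute configuration, and the count exceeds twelve steps.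

**Alternative 2:** an intramolecular Diels–Alder reaction. The bonds C4a–C9a and C9–C12 are cut, which leads to A2, a ring C arene carrying the dienophile C9=C9a and the diene C4a=C10–C11=C12 on neighbouring carbons. The forward step would close rings B and D at once and place the alkene at C10=C11. It was turned down because the C4a–C9a bond would form between two fully substituted sp2 carbons, both partners are electron-poor, and the diene needs the aryl group as an inside substituent. Nothing controls absolute configuration. Ring A would still have to be built afterwards from two hindered esters on vicinal quaternary carbons (four or more steps). The ordinary quinone Diels–Alder retron is absent, since a diene across C9/C12–C10 would leave the alkene at C11=C12.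

**Alternative 3:** a biomimetic isomerization. The target is an isomer of bis-quinone A3; the bonds C4a–C4b and C9–C9a are cut. Forward, ring C would tautomerize to a hydroxy-o-quinone methide, C4b would add to C4a, and the C9a enolate would add to C9. It was turned down because the first C–C bond has a better outlet: C4b can add to C11 (1,6-addition through the C10=C11 alkene), which forms a five-membered ring and re-aromatizes ring A. All stereocentres would arise from planar intermediates with no absolute control, and the face of C9a would rest on an unsecured preference. The route is short, but its one step cannot be defended.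

Key step: step 9

## Route

Step 1
Reactants: 1 2-bromo-4-methoxyphenol
Product: 2 2-bromo-4-methoxy-1-(propan-2-yloxy)benzene
Conditions: 2-bromopropane, K2CO3, DMF, 60 °C
Reagents that add atoms: 2-bromopropane, CC(C)Br
Why: Williamson ether synthesis on the phenoxide; the isopropyl ether withstands the lithium amide, the acid of step 3 and zerovalent nickel, and is later split by BCl3 without loss of the methyl ethers.

Step 2
Reactants: 2 2-bromo-4-methoxy-1-(propan-2-yloxy)benzene (2 equiv); 3 ethyl formate
Product: 6 bis[2-bromo-6-methoxy-3-(propan-2-yloxy)phenyl]methanol, via aryllithium 4 (not isolated), via aldehyde 5 (not isolated)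
Conditions: LiN(iPr)2, THF, −78 °C; 3 (0.5 equiv), −78 → 0 °C; 1 M HCl
Reagents that add atoms: none
Why: The hydrogen between Br and OMe is the most acidic, so directed ortho-metalation at −78 °C (cold enough to hold back aryne formation) gives 4; 4 formylates with 3 and a second equivalent adds to aldehyde 5 (double addition to a formate).

Step 3
Reactants: 6 bis[2-bromo-6-methoxy-3-(propan-2-yloxy)phenyl]methanol
Product: 7 bis[2-bromo-6-methoxy-3-(propan-2-yloxy)phenyl]methane
Conditions: Et3SiH, CF3CO2H, CH2Cl2, 0 °C
Reagents that add atoms: none
Why: Ionic hydrogenation: the acid ionizes the carbinol to a diarylmethyl cation stabilized by two ortho-methoxy groups and the silane delivers hydride; the aryl bromides and both kinds of ether are inert.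

Step 4
Reactants: 7 bis[2-bromo-6-methoxy-3-(propan-2-yloxy)phenyl]methane
Product: 8 1,8-dimethoxy-4,5-di(propan-2-yloxy)-9H-fluorene
Conditions: Ni(cod)2 (1.5 equiv), 2,2'-bipyridine, DMF, 60 °C
Reagents that add atoms: none
Why: Intramolecular reductive aryl–aryl coupling (Ullmann-type, mediated by zerovalent nickel): two oxidative additions and reductive elimination from a six-membered diarylnickel ring close ring B, the methylene tether holding the two C–Br carbons within bonding distance.

Step 5
Reactants: 9 prop-2-yn-1-ol
Product: 11 (Z)-3-iodo-2-methylprop-2-en-1-ol, via alkenylmagnesium alkoxide 10 (not isolated)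
Conditions: MeMgBr (2.5 equiv), CuI (10 mol %), THF, −10 → 23 °C; I2, −78 → 0 °C; 1 M HCl
Reagents that add atoms: methylmagnesium bromide, C[Mg]Br; iodine, II
Why: Copper-catalysed carbomagnesiation of the magnesium propargyl alkoxide delivers methyl to C2 and magnesium to C3 in an anti sense through a five-membered alkoxide chelate; iodine cleaves the C–Mg bond with retention, which sets the Z geometry.

Step 6
Reactants: 11 (Z)-3-iodo-2-methylprop-2-en-1-ol
Product: 12 (Z)-3-bromo-1-iodo-2-methylprop-1-ene
Conditions: PBr3, Et2O, 0 °C
Reagents that add atoms: phosphorus tribromide, BrP(Br)Br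
Why: The allylic alcohol is converted into the bromide through its phosphite ester (SN2 at the primary carbon); the alkenyl iodide and its geometry are not touched.

Step 7
Reactants: 8 1,8-dimethoxy-4,5-di(propan-2-yloxy)-9H-fluorene; 12 (Z)-3-bromo-1-iodo-2-methylprop-1-ene
Product: 14 9-[(Z)-3-iodo-2-methylprop-2-enyl]-1,8-dimethoxy-4,5-di(propan-2-yloxy)-9H-fluorene, via fluorenyllithium 13 (not isolated)
Conditions: n-BuLi (1.0 equiv), THF, −78 °C; 12, −78 → 0 °C
Reagents that add atoms: none
Why: Deprotonation at C9 gives the aromatic fluorenyl anion, which alkylates the primary allylic bromide by SN2; the two methoxy groups flanking C9 hinder a second alkylation, the delocalized anion should not exchange with the alkenyl iodide, and the product keeps its mirror plane.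

Step 8
Reactants: 14 9-[(Z)-3-iodo-2-methylprop-2-enyl]-1,8-dimethoxy-4,5-di(propan-2-yloxy)-9H-fluorene
Product: 15 9-[(Z)-3-iodo-2-methylprop-2-enyl]-1,8-dimethoxy-9H-fluorene-4,5-diol
Conditions: BCl3, CH2Cl2, −78 → 0 °C; H2O
Reagents that add atoms: none
Why: Lewis acid dealkylation: BCl3 cleaves the secondary isopropyl ethers well below the temperature at which aryl methyl ethers react, so only the two bay hydroxyl groups on C4 and C5 are freed.

Step 9
Reactants: 15 9-[(Z)-3-iodo-2-methylprop-2-enyl]-1,8-dimethoxy-9H-fluorene-4,5-diol
Product: 17 (4aS,9S)-5-hydroxy-8-methoxy-11-methyl-4a,9-(prop-1-ene-1,3-diyl)-4a,9a-dihydro-1H-fluorene-1,4(9H)-dione, via methyl dienol ether 16 (not isolated)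
Conditions: Pd(OAc)2 (5 mol %), AntPhos (10 mol %, the enantiomer that gives (4aS,9S)-17), K2CO3, toluene, 90 °C; then 1 M HCl, THF, 23 °C
Reagents that add atoms: water, O
Why: Proposed new method: oxidative addition of the Z-alkenyl iodide to zerovalent palladium, exchange of iodide for the potassium phenoxide of one ring, bonding of palladium to the ortho carbon C4a (an oxa-π-allyl) and reductive elimination form C4a–C10 and leave ring A as the 2,4-dienone 16; the closest known reaction type is the palladium-catalysed intramolecular arylative dearomatization of phenols, which is enantioselective with P-chiral monophosphines but has been used at para positions and on naphthols, not at a ring-fusion ortho carbon with an alkenyl halide and two enantiotopic phenol rings. Ring D closes as a six-membered ring across C9 and C4a of ring B (a 1,3-bridge that creates the bicyclo[3.2.1] core) by C–C reductive elimination from a seven-membered palladacycle. C9 becomes a stereocentre through the choice between the enantiotopic rings of Cs-symmetric 15, which the chiral ligand controls; the configuration of the quaternary C4a then follows from the tether, because the bridge can span only one face of ring B. The step needs ring selection (ligand), C- over O-alkenylation (a six-membered carbocycle against an eight-membered aryl alkenyl ether) and C4a over C9a (only the bay hydroxyl on C4 is free and C9a is meta to it, while the C1 oxygen is blocked as its methyl ether). The Z geometry of the iodide holds palladium and C12 cis, as the ring requires. Acid work-up hydrolyses the C1 methyl dienol ether of 16 to the C1 ketone, after which C9a carries hydrogen and is the only enolizable position of 17.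

Step 10
Reactants: 17 (4aS,9S)-5-hydroxy-8-methoxy-11-methyl-4a,9-(prop-1-ene-1,3-diyl)-4a,9a-dihydro-1H-fluorene-1,4(9H)-dione; 18 1-bromo-3-methylbut-2-ene
Product: 20 (4aR,9R,9aS)-5-hydroxy-8-methoxy-11-methyl-9a-(3-methylbut-2-enyl)-4a,9-(prop-1-ene-1,3-diyl)-4a,9a-dihydro-1H-fluorene-1,4(9H)-dione, via dilithium enolate 19 (not isolated)
Conditions: LiN(SiMe3)2 (2.2 equiv), THF, −78 °C; 18 (1.2 equiv), −78 → −20 °C; 1 M HCl
Reagents that add atoms: none
Why: Ketone enolate alkylation: one equivalent of base takes the C5 phenol, the second forms the only possible enolate (C1/C9a), and its carbon, softer and more basic than the chelated phenoxide, should take the allylic bromide; the electrophile should enter anti to the electron-rich ring C and syn to the C10–C12 bridge, as electrophiles do with 7-alkylidenebenzonorbornenes, which gives the cis A/B fusion and the 9aS centre.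

Step 11
Reactants: 20 (4aR,9R,9aS)-5-hydroxy-8-methoxy-11-methyl-9a-(3-methylbut-2-enyl)-4a,9-(prop-1-ene-1,3-diyl)-4a,9a-dihydro-1H-fluorene-1,4(9H)-dione
Product: 22 (4aR,9R,9aS)-5,8-dihydroxy-11-methyl-9a-(3-methylbut-2-enyl)-4a,9-(prop-1-ene-1,3-diyl)-4a,9a-dihydro-1H-fluorene-1,4(9H)-dione, via quinone 21 (not isolated)
Conditions: PhI(OAc)2, MeCN–H2O, 0 °C; then aq. Na2S2O4, EtOAc, 23 °C
Reagents that add atoms: water, O
Why: Oxidative demethylation of the p-methoxyphenol ring C to the p-quinone by trivalent iodine (water supplies the new oxygen on C8), then dithionite reduction of the quinone, which is reduced far more easily than the ring A ene-dione; no stereocentre is involved.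

## Compound list

1 | 2-bromo-4-methoxyphenol | COc1ccc(O)c(Br)c1 | starting material
2 | 2-bromo-4-methoxy-1-(propan-2-yloxy)benzene | COc1ccc(OC(C)C)c(Br)c1 | intermediate
3 | ethyl formate | CCOC=O | starting material
4 | [2-bromo-6-methoxy-3-(propan-2-yloxy)phenyl]lithium | [Li]c1c(Br)c(OC(C)C)ccc1OC | intermediate
5 | 2-bromo-6-methoxy-3-(propan-2-yloxy)benzaldehyde | O=Cc1c(Br)c(OC(C)C)ccc1OC | intermediate
6 | bis[2-bromo-6-methoxy-3-(propan-2-yloxy)phenyl]methanol | OC(c1c(Br)c(OC(C)C)ccc1OC)c1c(Br)c(OC(C)C)ccc1OC | intermediate
7 | bis[2-bromo-6-methoxy-3-(propan-2-yloxy)phenyl]methane | COc1ccc(OC(C)C)c(Br)c1Cc1c(Br)c(OC(C)C)ccc1OC | intermediate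
8 | 1,8-dimethoxy-4,5-di(propan-2-yloxy)-9H-fluorene | COc1ccc(OC(C)C)c2c1Cc1c(OC)ccc(OC(C)C)c12 | intermediate
9 | prop-2-yn-1-ol | OCC#C | starting material
10 | bromo[(Z)-3-(bromomagnesiooxy)-2-methylprop-1-enyl]magnesium | Br[Mg]/C=C(/C)CO[Mg]Br | intermediate
11 | (Z)-3-iodo-2-methylprop-2-en-1-ol | I/C=C(/C)CO | intermediate
12 | (Z)-3-bromo-1-iodo-2-methylprop-1-ene | I/C=C(/C)CBr | intermediate
13 | [1,8-dimethoxy-4,5-di(propan-2-yloxy)-9H-fluoren-9-yl]lithium | COc1ccc(OC(C)C)c2c1C([Li])c1c(OC)ccc(OC(C)C)c12 | intermediate
14 | 9-[(Z)-3-iodo-2-methylprop-2-enyl]-1,8-dimethoxy-4,5-di(propan-2-yloxy)-9H-fluorene | COc1ccc(OC(C)C)c2c1C(C/C(C)=C\I)c1c(OC)ccc(OC(C)C)c12 | intermediate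
15 | 9-[(Z)-3-iodo-2-methylprop-2-enyl]-1,8-dimethoxy-9H-fluorene-4,5-diol (achiral, Cs-symmetric) | COc1ccc(O)c2c1C(C/C(C)=C\I)c1c(OC)ccc(O)c12 | intermediate
16 | 5-hydroxy-1,8-dimethoxy-11-methyl-4a,9-(prop-1-ene-1,3-diyl)-4a,9-dihydro-4H-fluoren-4-one, C4a and C9 arranged as in 17 | C12=C(OC)C=CC(=O)[C@@]13C=C(C)C[C@@H]2c1c(OC)ccc(O)c13 | intermediate
17 | (4aS,9S)-5-hydroxy-8-methoxy-11-methyl-4a,9-(prop-1-ene-1,3-diyl)-4a,9a-dihydro-1H-fluorene-1,4(9H)-dione; C9a–H not fixed (enolizable); same spatial arrangement at C4a and C9 as in 22, the descriptors differ only because C9a bears H | C12C(=O)C=CC(=O)[C@@]13C=C(C)C[C@@H]2c1c(OC)ccc(O)c13 | intermediate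
18 | 1-bromo-3-methylbut-2-ene | CC(C)=CCBr | starting material
19 | dilithium salt of 17 (C1 enolate and C5 phenoxide) | C12=C(O[Li])C=CC(=O)[C@@]13C=C(C)C[C@@H]2c1c(OC)ccc(O[Li])c13 | intermediate
20 | (4aR,9R,9aS)-5-hydroxy-8-methoxy-11-methyl-9a-(3-methylbut-2-enyl)-4a,9-(prop-1-ene-1,3-diyl)-4a,9a-dihydro-1H-fluorene-1,4(9H)-dione | CC(C)=CC[C@@]12C(=O)C=CC(=O)[C@@]13C=C(C)C[C@@H]2c1c(OC)ccc(O)c13 | intermediate
21 | 11-methyl-9a-(3-methylbut-2-enyl)-4a,9-(prop-1-ene-1,3-diyl)-4a,9a-dihydro-1H-fluorene-1,4,5,8(9H)-tetrone, stereocentres arranged as in 20 | CC(C)=CC[C@@]12C(=O)C=CC(=O)[C@@]13C=C(C)C[C@@H]2C1=C3C(=O)C=CC1=O | intermediate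
22 | (4aR,9R,9aS)-5,8-dihydroxy-11-methyl-9a-(3-methylbut-2-enyl)-4a,9-(prop-1-ene-1,3-diyl)-4a,9a-dihydro-1H-fluorene-1,4(9H)-dione (CNP0513322.1) | CC(C)=CC[C@@]12C(=O)C=CC(=O)[C@@]13C=C(C)C[C@@H]2c1c(O)ccc(O)c13 | target

## Step count and least certain steps

Total step count: 11. Longest linear sequence: 9 steps (steps 1, 2, 3, 4, 7, 8, 9, 10, 11); steps 5 and 6 make the side chain.

**Step 9 (key step, the one step beyond known chemistry).** The alkenylpalladium may be reduced or may couple at oxygen instead of at the hindered ring-fusion carbon, and the ligand may discriminate poorly between the two enantiotopic phenol rings; the enantiomer of AntPhos that favours the required ring is fixed in a first screen.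

The fallback uses known reactions only; it sets out from 15 and comes back at 17. Enantiotopic-group-selective mono-acetylation of 15 with a lipase and vinyl acetate should give the monoacetate 4-hydroxy-9-[(Z)-3-iodo-2-methylprop-2-enyl]-1,8-dimethoxy-9H-fluoren-5-yl acetate F1. PhI(OAc)2 in MeOH should oxidise only the free p-methoxyphenol ring, to the quinone monoketal F2. An intramolecular Nozaki–Hiyama–Kishi reaction (CrCl2, NiCl2 cat., DMF) should add C10 to the C4 ketone and give the seven-membered tertiary alcohol F3. Aqueous CF3CO2H should hydrolyse the ketal to the p-quinol F4, which should undergo the quinol–enedione rearrangement: a 1,2-shift of the alkenyl carbon C10 from C4 to C4a, on the face fixed by the tether, gives the C5 acetate of 17 F5. K2CO3 in MeOH then frees the phenol and gives 17.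

**Step 10.** The electrophile may approach the bridging enolate carbon from the ring C side (wrong configuration at C9a), or the hindered enolate may be alkylated at oxygen.

The fallback sets out from 17 and comes back at 20; it puts the face under catalyst control. Double acylation (KN(SiMe3)2, allyl chloroformate) should give the bis(allyl carbonate) of 17 F6. Decarboxylative allylation with Pd2(dba)3 and (S)- or (R)-t-BuPHOX (the matched antipode), followed by morpholine in the same flask to remove the allyl group that ends up on the C5 oxygen, should give the C9a-allyl analogue of 20 F7. Cross-metathesis with 2-methylbut-2-ene (second-generation Grubbs catalyst, CH2Cl2, 40 °C) turns allyl into prenyl and gives 20.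

**Step 4.** The coupling may stall after the first oxidative addition and end in protodebromination, because reductive elimination must force two isopropoxy groups into the bay region while the ring becomes planar.

The fallback sets out from 2 and comes back at 8; it makes the biaryl bond intermolecularly and closes ring B at C9–C8a instead. Bromine–lithium exchange on 2 (n-BuLi), then B(OMe)3 and acid, should give [5-methoxy-2-(propan-2-yloxy)phenyl]boronic acid F8. Aldehyde 5 is isolated this time (metalation as in step 2, N,N-dimethylformamide as electrophile). Suzuki coupling of 5 with F8 (Pd(OAc)2, SPhos, K3PO4) should give 3,5'-dimethoxy-2',6-di(propan-2-yloxy)biphenyl-2-carbaldehyde F9. Oxidative acyl radical cyclization (t-BuOOH, 1,2-dichloroethane, 100 °C) onto the free position ortho to the biaryl bond should give 1,8-dimethoxy-4,5-di(propan-2-yloxy)-9H-fluoren-9-one F10. Wolff–Kishner reduction (N2H4·H2O, KOH, diethylene glycol) gives 8.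

## Further compounds

F1 | step 9 | 4-hydroxy-9-[(Z)-3-iodo-2-methylprop-2-enyl]-1,8-dimethoxy-9H-fluoren-5-yl acetate, C9 configured so that the free phenol ring becomes ring A | I/C=C(/C)C[C@H]1c2c(OC)ccc(O)c2-c2c(OC(C)=O)ccc(OC)c21
F2 | step 9 | 9-[(Z)-3-iodo-2-methylprop-2-enyl]-1,1,8-trimethoxy-4-oxo-4,9-dihydro-1H-fluoren-5-yl acetate | I/C=C(/C)C[C@H]1C2=C(c3c(OC(C)=O)ccc(OC)c31)C(=O)C=CC2(OC)OC
F3 | step 9 | 4-hydroxy-1,1,8-trimethoxy-11-methyl-4,9-(prop-1-ene-1,3-diyl)-4,9-dihydro-1H-fluoren-5-yl acetate (C10 bonded to C4) | CC1=C[C@]2(O)C=CC(OC)(OC)C3=C2c2c(OC(C)=O)ccc(OC)c2[C@H]3C1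
F4 | step 9 | 4-hydroxy-8-methoxy-11-methyl-1-oxo-4,9-(prop-1-ene-1,3-diyl)-4,9-dihydro-1H-fluoren-5-yl acetate (p-quinol) | CC1=C[C@]2(O)C=CC(=O)C3=C2c2c(OC(C)=O)ccc(OC)c2[C@H]3C1
F5 | step 9 | C5 acetate of 17 | C12C(=O)C=CC(=O)[C@@]13C=C(C)C[C@@H]2c1c(OC)ccc(OC(C)=O)c13
F6 | step 10 | bis(allyl carbonate) of 17 (on the C1 enol oxygen and the C5 phenol oxygen) | C12=C(OC(=O)OCC=C)C=CC(=O)[C@@]13C=C(C)C[C@@H]2c1c(OC)ccc(OC(=O)OCC=C)c13
F7 | step 10 | (4aR,9R,9aS)-5-hydroxy-8-methoxy-11-methyl-9a-(prop-2-enyl)-4a,9-(prop-1-ene-1,3-diyl)-4a,9a-dihydro-1H-fluorene-1,4(9H)-dione | C=CC[C@@]12C(=O)C=CC(=O)[C@@]13C=C(C)C[C@@H]2c1c(OC)ccc(O)c13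
F8 | step 4 | [5-methoxy-2-(propan-2-yloxy)phenyl]boronic acid | COc1ccc(OC(C)C)c(B(O)O)c1
F9 | step 4 | 3,5'-dimethoxy-2',6-di(propan-2-yloxy)biphenyl-2-carbaldehyde | O=Cc1c(OC)ccc(OC(C)C)c1-c1cc(OC)ccc1OC(C)C
F10 | step 4 | 1,8-dimethoxy-4,5-di(propan-2-yloxy)-9H-fluoren-9-one | COc1ccc(OC(C)C)c2c1C(=O)c1c(OC)ccc(OC(C)C)c12
A1 | alternative 1 | (4aR,9R,9aS)-4a-ethenyl-5,8-dimethoxy-9-(2-methylprop-2-enyl)-9a-(3-methylbut-2-enyl)-4a,9a-dihydro-1H-fluorene-1,4(9H)-dione | CC(C)=CC[C@@]12C(=O)C=CC(=O)[C@]1(C=C)c1c(OC)ccc(OC)c1[C@H]2CC(C)=C
A2 | alternative 2 | methyl (2E)-2-{2-[(1Z)-2-(methoxycarbonyl)-5-methylhexa-1,4-dien-1-yl]-3,6-dimethoxyphenyl}-4-methylpenta-2,4-dienoate | COC(=O)/C(CC=C(C)C)=C\c1c(OC)ccc(OC)c1/C(C(=O)OC)=C\C(C)=C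
A3 | alternative 3 | 2-(3-methylbut-2-enyl)-3-[(1Z)-2-methyl-4-(3,6-dioxocyclohexa-1,4-dien-1-yl)but-1-en-1-yl]cyclohexa-2,5-diene-1,4-dione | O=C1C=CC(=O)C(CC=C(C)C)=C1/C=C(C)\CCC1=CC(=O)C=CC1=O
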